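**Plan**

- Numbering is that of eudesmane: ring A = C1–C5 and C10, ring B = C5–C10. The target is a cis-fused eudesman-8-one with 3α-angelate, 4α-acetate/4β-methyl, 5β-H, 7β-isopropyl and 10β-methyl.
- Retrosynthetic cuts: the two ester C–O bonds, the C10–CH3 bond (conjugate addition), the saturation of ring B (Birch reduction), the C3–O bond (Baeyer–Villiger, from an acetyl group), then C1–C2 and C3–C4 together (photoenolization/Diels–Alder), and last the aryl–acetyl bond.
- Enabling feature: ring B has the substitution pattern of thymol (C7 isopropyl, C8 oxygen, C10 bearing C1), and C4 is a methyl carbinol on C5, para to the C8 oxygen and next to the C3 oxygen. 4-Acetylthymol methyl ether therefore already holds C4, its methyl, C1 (as the ortho methyl) and all of ring B; only C2–C3 come from methyl vinyl ketone.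
- Forward order: ring B is bought as an arene, ring A is closed on it by the photochemical [4+2], ring B is then dearomatised and methylated at C10, and the two esters go on last.
- Stereochemistry: C3 and C4 come from the endo addition of the (E)-photoenol (cis) inside a chiral titanium TADDOLate (absolute sense). C5 is set by equilibration, C10 by cuprate addition cis to H5, C7 by equilibration next to the ketone. The angelate geometry is bought with angelic acid.

Key step: step 2

Assumption: the (R,R)-TADDOL titanium complex is taken to give the (1R,2R) adduct; if the sense of induction is the opposite one, the (S,S) ligand is used and nothing else changes.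

Remark: C7 stays epimerisable until the end of step 7; 12 and 13 are drawn as the epimers expected there, and either C7 epimer converges on 14.

**Step 1**
Reactants: 1 thymol methyl ether; 2 acetyl chloride
Product: 3 1-[4-methoxy-2-methyl-5-(propan-2-yl)phenyl]ethan-1-one
Conditions: AlCl3 (1.1 equiv), CH2Cl2, 0 °C; ice/aq. HCl
Reagents that add atoms: none
Why: Friedel–Crafts acylation, directed by the methoxy group to its para position, the only activated site that is not flanked by two substituents; no stereocentre is formed.

**Step 2**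
Reactants: 3 1-[4-methoxy-2-methyl-5-(propan-2-yl)phenyl]ethan-1-one; 4 methyl vinyl ketone
Product: 6 1-[(1R,2R)-1-hydroxy-6-methoxy-1-methyl-7-(propan-2-yl)-1,2,3,4-tetrahydronaphthalen-2-yl]ethan-1-one, via photoenol 5 (not isolated)
Conditions: Ti(Oi-Pr)4 (1.2 equiv), (R,R)-TADDOL (1.2 equiv), 4 Å MS, toluene, rt; then 4 (3 equiv), hν (365 nm), −10 °C, degassed; aq. NaHCO3
Reagents that add atoms: none
Why: Proposed new method: excitation of ketone 3 and 1,5-hydrogen transfer from the ortho methyl group (C1) to the carbonyl oxygen give the (E)-hydroxy-ortho-quinodimethane 5, which is expected to exchange onto titanium as a dienolate while the same metal binds the carbonyl oxygen of 4, so that the cycloaddition runs inside the chiral TADDOLate; the closest known reaction is the Ti(Oi-Pr)4-promoted photoenolization/Diels–Alder reaction of 2-methylbenzaldehydes with enones and its TADDOL-controlled enantioselective form, which has not been shown for an aryl methyl ketone with an acyclic enone. Ring A closes in an intermolecular, concerted [4+2] cycloaddition in which C1–C2 and C3–C4 form together and ring B regains its aromaticity, which drives the reaction. The hydroxyl group makes the methylene terminus (C1) the more nucleophilic end of the diene, so it bonds to the β-carbon of the enone and the acetyl-bearing carbon bonds to the carbinol carbon (ortho regiochemistry). C3 and C4 are set relative to each other by the endo transition state of the (E)-dienol, which puts the acetyl group cis to the hydroxyl group, and in the absolute sense by the (R,R)-TADDOL ligand, which blocks one face of the titanium-bound dienol. The step needs the (E)-dienol, ortho orientation and endo approach; the first is secured because the (Z)-dienol returns to 3 by a fast 1,5-hydrogen shift, the other two by the hydroxyl group on the diene terminus and its titanium bridge to the enone carbonyl.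

**Step 3**
Reactants: 6 1-[(1R,2R)-1-hydroxy-6-methoxy-1-methyl-7-(propan-2-yl)-1,2,3,4-tetrahydronaphthalen-2-yl]ethan-1-one
Product: 7 (1S,2R)-1-hydroxy-6-methoxy-1-methyl-7-(propan-2-yl)-1,2,3,4-tetrahydronaphthalen-2-yl acetate
Conditions: mCPBA, NaHCO3, CH2Cl2, 0 °C to rt
Reagents that add atoms: 3-chloroperoxybenzoic acid (mCPBA), OOC(=O)c1cccc(Cl)c1
Why: Baeyer–Villiger oxidation, in which the secondary ring carbon migrates in preference to methyl and with retention, so the C3 oxygen takes the place of the acetyl group on the same face, while the bicarbonate buffer keeps the acid-labile tertiary 4-methoxybenzylic alcohol from ionising.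

**Step 4**
Reactants: 7 (1S,2R)-1-hydroxy-6-methoxy-1-methyl-7-(propan-2-yl)-1,2,3,4-tetrahydronaphthalen-2-yl acetate
Product: 8 (1S,2R)-6-methoxy-1-methyl-7-(propan-2-yl)-1,2,3,4-tetrahydronaphthalene-1,2-diol
Conditions: K2CO3 (0.2 equiv), MeOH, rt
Reagents that add atoms: none
Why: Base-catalysed transesterification (methanolysis) of the secondary acetate, which breaks no C–O bond at a stereocentre and is safe because no carbonyl group is left β to the tertiary alcohol for a retro-aldol cleavage.

**Step 5**
Reactants: 8 (1S,2R)-6-methoxy-1-methyl-7-(propan-2-yl)-1,2,3,4-tetrahydronaphthalene-1,2-diol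
Product: 10 (1S,2R)-6-methoxy-1-methyl-7-(propan-2-yl)-1,2,3,4,5,8-hexahydronaphthalene-1,2-diol, via dilithium dialkoxide 9 (not isolated)
Conditions: n-BuLi (2.1 equiv), THF, −78 °C; then Li, NH3(l), t-BuOH, −78 to −33 °C; MeOH, then NH4Cl
Reagents that add atoms: none
Why: Birch reduction of an anisole with the substitution pattern of thymol methyl ether, so the two hydrogens enter at the unsubstituted C6 and C9 and leave the enol ether C7=C8 and the tetrasubstituted C5=C10 alkene, while the benzylic C4–O bond should survive because it is held as a lithium alkoxide (a very poor leaving group) and sits para to the methoxy group, on a node of the half-filled orbital of the radical anion; no stereocentre is formed or touched.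

**Step 6**
Reactants: 10 (1S,2R)-6-methoxy-1-methyl-7-(propan-2-yl)-1,2,3,4,5,8-hexahydronaphthalene-1,2-diol
Product: 12 (3S,4aS,5S,6R)-5,6-dihydroxy-5-methyl-3-(propan-2-yl)-4,4a,5,6,7,8-hexahydronaphthalen-2(3H)-one, via deconjugated enone 11 (not isolated)
Conditions: (CO2H)2, THF/H2O, 0 °C to rt; then DBU, CH2Cl2, rt
Reagents that add atoms: water, O
Why: Mild acid hydrolysis of the enol ether gives the deconjugated ketone, and base-catalysed double-bond migration through the dienolate (the shift that turns Birch-derived β,γ-enones into conjugated enones, as in the passage from thymol methyl ether to piperitone) gives the C9=C10 enone, in which C5 is protonated reversibly and should settle as the more stable epimer with its hydrogen anti to the C4 oxygen, the one whose ring A chair keeps the C4 methyl and the C3 hydroxyl equatorial.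

**Step 7**
Reactants: 12 (3S,4aS,5S,6R)-5,6-dihydroxy-5-methyl-3-(propan-2-yl)-4,4a,5,6,7,8-hexahydronaphthalen-2(3H)-one
Product: 14 (3R,4aS,5S,6R,8aR)-5,6-dihydroxy-5,8a-dimethyl-3-(propan-2-yl)octahydronaphthalen-2(1H)-one, via 7-epi-decalone 13 (not isolated)
Conditions: Me2CuLi (5 equiv), Et2O, −20 to 0 °C; aq. NH4Cl; then NaOMe (0.2 equiv), MeOH, rt
Reagents that add atoms: lithium dimethylcuprate (Me2CuLi), [Li+].C[Cu-]C
Why: Conjugate addition of a Gilman cuprate to an octalone of the 4,4a,5,6,7,8-hexahydronaphthalen-2(3H)-one type, which is known to place the angular methyl cis to the ring-fusion hydrogen and here also anti to the axial C4 oxygen, sets C10 (cis-fused decalin), after which NaOMe equilibrates C7 next to the ketone to the epimer with the isopropyl group equatorial on the cis-decalin chair.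

**Step 8**
Reactants: 14 (3R,4aS,5S,6R,8aR)-5,6-dihydroxy-5,8a-dimethyl-3-(propan-2-yl)octahydronaphthalen-2(1H)-one; 15 angelic acid
Product: 17 (1S,2R,4aR,7R,8aS)-1-hydroxy-1,4a-dimethyl-6-oxo-7-(propan-2-yl)decahydronaphthalen-2-yl (2Z)-2-methylbut-2-enoate, via mixed anhydride 16 (not isolated)
Conditions: 15, 2,4,6-Cl3C6H2COCl, Et3N, toluene, rt; then 14, toluene, 80 °C
Reagents that add atoms: none
Why: Yamaguchi esterification through mixed anhydride 16 without a nucleophilic catalyst, which acylates only the secondary C3 hydroxyl (the tertiary C4 hydroxyl is too hindered), attacks the unhindered angeloyl carbonyl and avoids the Z to E isomerisation to the tiglate; the C3–O bond is not broken, so its configuration is kept.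

**Step 9**
Reactants: 17 (1S,2R,4aR,7R,8aS)-1-hydroxy-1,4a-dimethyl-6-oxo-7-(propan-2-yl)decahydronaphthalen-2-yl (2Z)-2-methylbut-2-enoate
Product: 18 (1S,2R,4aR,7R,8aS)-1-(acetyloxy)-1,4a-dimethyl-6-oxo-7-(propan-2-yl)decahydronaphthalen-2-yl (2Z)-2-methylbut-2-enoate
Conditions: Ac2O, DMAP, Et3N, CH2Cl2, rt to 40 °C
Reagents that add atoms: acetic anhydride, CC(=O)OC(C)=O
Why: DMAP-catalysed acyl transfer (Steglich-type acetylation) to the only remaining hydroxyl, the tertiary one at C4, with retention because the C–O bond is not broken, while the ketone and the angelate are inert under these conditions.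

**Compound list**

1 | thymol methyl ether (2-isopropyl-5-methylanisole) | COc1cc(C)ccc1C(C)C | starting material
2 | acetyl chloride | CC(Cl)=O | starting material
3 | 1-[4-methoxy-2-methyl-5-(propan-2-yl)phenyl]ethan-1-one | CC(=O)c1cc(C(C)C)c(OC)cc1C | intermediate
4 | methyl vinyl ketone (but-3-en-2-one) | C=CC(C)=O | starting material
5 | (1E)-1-[4-methoxy-6-methylidene-3-(propan-2-yl)cyclohexa-2,4-dien-1-ylidene]ethan-1-ol, the (E)-photoenol, hydroxyl turned away from the methylidene group (not isolated) | C=C1C=C(OC)C(C(C)C)=C/C1=C(\O)C | intermediate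
6 | 1-[(1R,2R)-1-hydroxy-6-methoxy-1-methyl-7-(propan-2-yl)-1,2,3,4-tetrahydronaphthalen-2-yl]ethan-1-one, acetyl cis to hydroxyl | CC(=O)[C@@H]1CCc2cc(OC)c(C(C)C)cc2[C@]1(C)O | intermediate
7 | (1S,2R)-1-hydroxy-6-methoxy-1-methyl-7-(propan-2-yl)-1,2,3,4-tetrahydronaphthalen-2-yl acetate | CC(=O)O[C@@H]1CCc2cc(OC)c(C(C)C)cc2[C@]1(C)O | intermediate
8 | (1S,2R)-6-methoxy-1-methyl-7-(propan-2-yl)-1,2,3,4-tetrahydronaphthalene-1,2-diol, cis diol | O[C@@H]1CCc2cc(OC)c(C(C)C)cc2[C@]1(C)O | intermediate
9 | dilithium dialkoxide of 8 (not isolated) | [Li+].[Li+].[O-][C@@H]1CCc2cc(OC)c(C(C)C)cc2[C@]1(C)[O-] | intermediate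
10 | (1S,2R)-6-methoxy-1-methyl-7-(propan-2-yl)-1,2,3,4,5,8-hexahydronaphthalene-1,2-diol (C5=C10 and C7=C8 alkenes) | O[C@@H]1CCC2=C(CC(C(C)C)=C(OC)C2)[C@]1(C)O | intermediate
11 | (5S,6R)-5,6-dihydroxy-5-methyl-3-(propan-2-yl)-3,4,5,6,7,8-hexahydronaphthalen-2(1H)-one, C5=C10 alkene, both C7 epimers (not isolated) | O[C@@H]1CCC2=C(CC(C(C)C)C(=O)C2)[C@]1(C)O | intermediate
12 | (3S,4aS,5S,6R)-5,6-dihydroxy-5-methyl-3-(propan-2-yl)-4,4a,5,6,7,8-hexahydronaphthalen-2(3H)-one (C9=C10 enone, 5β-H, 7α-isopropyl) | O[C@@H]1CCC2=CC(=O)[C@H](C(C)C)C[C@@H]2[C@]1(C)O | intermediate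
13 | (3S,4aS,5S,6R,8aR)-5,6-dihydroxy-5,8a-dimethyl-3-(propan-2-yl)octahydronaphthalen-2(1H)-one, cis-fused, 7α-isopropyl (not isolated) | O[C@@H]1CC[C@]2(C)CC(=O)[C@H](C(C)C)C[C@@H]2[C@]1(C)O | intermediate
14 | (3R,4aS,5S,6R,8aR)-5,6-dihydroxy-5,8a-dimethyl-3-(propan-2-yl)octahydronaphthalen-2(1H)-one, cis-fused, 7β-isopropyl | O[C@@H]1CC[C@]2(C)CC(=O)[C@@H](C(C)C)C[C@@H]2[C@]1(C)O | intermediate
15 | angelic acid, (2Z)-2-methylbut-2-enoic acid | C/C=C(/C)C(=O)O | starting material
16 | (2Z)-2-methylbut-2-enoic 2,4,6-trichlorobenzoic anhydride (not isolated) | C/C=C(/C)C(=O)OC(=O)c1c(Cl)cc(Cl)cc1Cl | intermediate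
17 | (1S,2R,4aR,7R,8aS)-1-hydroxy-1,4a-dimethyl-6-oxo-7-(propan-2-yl)decahydronaphthalen-2-yl (2Z)-2-methylbut-2-enoate | C/C=C(/C)C(=O)O[C@@H]1CC[C@]2(C)CC(=O)[C@@H](C(C)C)C[C@@H]2[C@]1(C)O | intermediate
18 | (1S,2R,4aR,7R,8aS)-1-(acetyloxy)-1,4a-dimethyl-6-oxo-7-(propan-2-yl)decahydronaphthalen-2-yl (2Z)-2-methylbut-2-enoate (CNP0322180.1) | C/C=C(/C)C(=O)O[C@@H]1CC[C@]2(C)CC(=O)[C@@H](C(C)C)C[C@@H]2[C@]1(C)OC(C)=O | target

**Totals**

Total step count: 9. Longest linear sequence: 9 steps (1 to 18).

**Steps most likely to fail**

Step 2. The titanium TADDOLate may discriminate poorly between the two faces of the bound dienol, or give the opposite sense. Binding of titanium to the ketone may also slow the hydrogen transfer and lower conversion. The fallback uses known chemistry only and sets out from 3 and 4. Irradiation at 365 nm in degassed toluene without any additive should give the racemic cis adduct, that is 6 together with the enantiomeric adduct F1. Baeyer–Villiger oxidation as in step 3 then gives 7 together with the enantiomeric acetate F2. Hydrolysis with Burkholderia cepacia lipase (phosphate buffer pH 7, t-BuOMe, 30 °C) should cleave only the (2R)-acetate 7, the fast-reacting enantiomer by the empirical size rule for secondary alcohols, and so deliver diol 8. Unreacted F2 is removed by chromatography. The route is rejoined at 8.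

Step 5. The benzylic C4–O bond may be cleaved reductively once t-BuOH protonates the alkoxide, and the electron-rich, fully substituted anisole may be reduced only in part. The fallback dearomatises by hydrogenation instead of electron transfer and sets out from 8.
- LiBH(s-Bu)3 in refluxing THF cleaves the aryl methyl ether to the phenol triol F3.
- H2 (50 bar) over Rh/Al2O3 in i-PrOH, a catalyst that reduces arenes with little benzylic hydrogenolysis, gives the perhydro triol F4. It forms as a mixture at the four new centres (C5, C7, C8, C10), all of which are erased or re-equilibrated later.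
- 2,2-Dimethoxypropane with PPTS ties the cis-3,4-diol as the acetonide alcohol F5.
- Dess–Martin periodinane oxidises the C8 alcohol to the acetonide ketone F6.
- LiN(i-Pr)2 and Me3SiCl at −78 °C give the less substituted silyl enol ether F7 (C8=C9).
- Pd(OAc)2 in MeCN (Saegusa–Ito oxidation) gives the enone acetonide F8, which DBU equilibrates at C5 and C7.
- Aqueous AcOH removes the acetonide and returns the route to 12.

Step 6. The tertiary allylic C4 alcohol may ionise during the acidic hydrolysis. Under the base, water may be lost across C4/C5 (vinylogous β-elimination), ring A may open by a vinylogous retro-aldol, or the epimer ratio at C5 may be unfavourable. The fallback masks both hydroxyls before ring B is unmasked, so that a bulky silyloxy group on the α face of C4 steers both the protonation at C5 and the later cuprate to the β face. It sets out from 10.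
- Et3SiOSO2CF3 and 2,6-lutidine (CH2Cl2, −78 °C) give the bis(triethylsilyl) diene F9.
- Oxalic acid and then DBU, as in step 6, give the silylated deconjugated ketone F10 and from it the silylated conjugated enone F11.
- Me2CuLi gives the silylated 7-epi-decalone F12.
- Bu4NF removes both silyl groups to give 13, and NaOMe in MeOH then gives 14, where the route is rejoined.

**Further compounds**

F1 | step 2 | 1-[(1S,2S)-1-hydroxy-6-methoxy-1-methyl-7-(propan-2-yl)-1,2,3,4-tetrahydronaphthalen-2-yl]ethan-1-one (enantiomer of 6) | CC(=O)[C@H]1CCc2cc(OC)c(C(C)C)cc2[C@@]1(C)O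
F2 | step 2 | (1R,2S)-1-hydroxy-6-methoxy-1-methyl-7-(propan-2-yl)-1,2,3,4-tetrahydronaphthalen-2-yl acetate (enantiomer of 7) | CC(=O)O[C@H]1CCc2cc(OC)c(C(C)C)cc2[C@@]1(C)O
F3 | step 5 | (1S,2R)-1-methyl-7-(propan-2-yl)-1,2,3,4-tetrahydronaphthalene-1,2,6-triol | O[C@@H]1CCc2cc(O)c(C(C)C)cc2[C@]1(C)O
F4 | step 5 | (1S,2R)-1-methyl-7-(propan-2-yl)decahydronaphthalene-1,2,6-triol, mixture at C4a, C6, C7 and C8a | O[C@@H]1CCC2CC(O)C(C(C)C)CC2[C@]1(C)O
F5 | step 5 | 1,2-O-isopropylidene derivative (acetonide) of F4 | CC1(C)O[C@@H]2CCC3CC(O)C(C(C)C)CC3[C@]2(C)O1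
F6 | step 5 | acetonide ketone, the C8 (naphthalene C6) ketone from F5 | CC1(C)O[C@@H]2CCC3CC(=O)C(C(C)C)CC3[C@]2(C)O1
F7 | step 5 | trimethylsilyl enol ether of F6 (C8=C9) | CC1(C)O[C@@H]2CCC3C=C(O[Si](C)(C)C)C(C(C)C)CC3[C@]2(C)O1
F8 | step 5 | 5,6-O-isopropylidene derivative (acetonide) of enone 12 | CC1(C)O[C@@H]2CCC3=CC(=O)[C@H](C(C)C)C[C@@H]3[C@]2(C)O1
F9 | step 6 | bis(triethylsilyl) ether of 10 | CC[Si](CC)(CC)O[C@@H]1CCC2=C(CC(C(C)C)=C(OC)C2)[C@]1(C)O[Si](CC)(CC)CC
F10 | step 6 | bis(triethylsilyl) ether of 11 | CC[Si](CC)(CC)O[C@@H]1CCC2=C(CC(C(C)C)C(=O)C2)[C@]1(C)O[Si](CC)(CC)CC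
F11 | step 6 | bis(triethylsilyl) ether of 12 | CC[Si](CC)(CC)O[C@@H]1CCC2=CC(=O)[C@H](C(C)C)C[C@@H]2[C@]1(C)O[Si](CC)(CC)CC
F12 | step 6 | bis(triethylsilyl) ether of 13 | CC[Si](CC)(CC)O[C@@H]1CC[C@]2(C)CC(=O)[C@H](C(C)C)C[C@@H]2[C@]1(C)O[Si](CC)(CC)CC
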